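Ring A of the target is a resorcinol-type benzoate: C1 carries the ester carbon, C2 the diaryl ketone, C3 and C5 the oxygens. C1 and its ester are therefore cut out together as dimethyl oxalate, leaving C2–C6 as the chain of an aryl 1,3,5-triketone whose aryl group is the protected orcinol ring B. In one operation the triketone polyanion is acylated at its terminal carbon C6 by the oxalate, the C2 methylene closes onto the new keto carbonyl C1, and dehydration aromatizes ring A with the hindered C2 ketone already in place. The precursor is 1-[2,6-bis(methoxymethoxy)-4-methylphenyl]hexane-1,3,5-trione.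

Key step: step 5

Remark: ring B is carried as its bis(methoxymethyl) ether, which directs lithiation cleanly to the carbon between the two oxygens where benzyl ethers would risk benzylic metalation, and O5 of ring A is carried as a benzyl ether so that the last deprotection is a neutral hydrogenolysis that the aryl acetate tolerates.

Step 1
Reactants: 1 orcinol (5-methylbenzene-1,3-diol)
Product: 2 1,3-bis(methoxymethoxy)-5-methylbenzene
Conditions: NaH, MOMCl, THF/DMF, 0 °C → rt
Reagents that add atoms: chloromethyl methyl ether, COCCl
Why: Williamson etherification of both phenoxides of the symmetrical diol with the reactive alpha-chloro ether should install the two methoxymethyl ethers.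

Step 2
Reactants: 2 1,3-bis(methoxymethoxy)-5-methylbenzene
Product: 4 2,6-bis(methoxymethoxy)-4-methylbenzaldehyde, via aryllithium 3 (not isolated)
Conditions: n-BuLi, TMEDA, THF, 0 °C; DMF, 0 °C → rt; H2O
Reagents that add atoms: N,N-dimethylformamide, CN(C)C=O
Why: directed ortho-metalation, with both acetal oxygens chelating lithium, should remove the proton on the carbon between them, and the aryllithium is then formylated by DMF (Bouveault-type formylation).

Step 3
Reactants: 4 2,6-bis(methoxymethoxy)-4-methylbenzaldehyde; 5 acetylacetone (pentane-2,4-dione)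
Product: 7 racemic 6-[2,6-bis(methoxymethoxy)-4-methylphenyl]-6-hydroxyhexane-2,4-dione, via acetylacetone dianion 6 (not isolated)
Conditions: LiN(iPr)2 (LDA, 2.6 equiv), 5 (1.3 equiv), THF, −78 → 0 °C; then 4, −78 °C; AcOH
Reagents that add atoms: none
Why: the 1,3-dianion of the diketone reacts at its terminal, more basic carbanion in an aldol addition to the aldehyde, and the new carbinol centre forms racemic and is erased in step 4.

Step 4
Reactants: 7 racemic 6-[2,6-bis(methoxymethoxy)-4-methylphenyl]-6-hydroxyhexane-2,4-dione
Product: 8 1-[2,6-bis(methoxymethoxy)-4-methylphenyl]hexane-1,3,5-trione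
Conditions: Dess–Martin periodinane, pyridine, CH2Cl2, 0 °C → rt
Reagents that add atoms: none
Why: Dess–Martin oxidation should convert the benzylic secondary alcohol into the aryl ketone under buffered, nearly neutral conditions that spare the acetal ethers and the enolized diketone.

Step 5
Reactants: 8 1-[2,6-bis(methoxymethoxy)-4-methylphenyl]hexane-1,3,5-trione; 9 dimethyl oxalate
Product: 13 methyl 2-[2,6-bis(methoxymethoxy)-4-methylbenzoyl]-3,5-dihydroxybenzoate, via triketone trianion 10 (not isolated), via tetraoxo ester 11 (not isolated), via aldol carbinol 12 (not isolated)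
Conditions: LiN(iPr)2 (4.2 equiv), THF, −78 → 0 °C; (CO2Me)2 (1.1 equiv), −78 → −20 °C; AcOH; NaOAc, MeOH, rt
Reagents that add atoms: none
Why: Three equivalents of the amide base should convert 8 into trianion 10, whose terminal C6 carbanion is formed last and is the most nucleophilic site, so it is acylated by one ester group of the oxalate in a Claisen condensation, while a fourth equivalent of base takes up the more acidic product 11 and so guards its keto carbonyl against a second addition. After protonation and mild acetate buffering, the doubly activated C2 methylene of 11 should add to the C1 keto carbonyl in a 6-(enolendo)-exo-trig aldol closure to carbinol 12, which loses water and enolizes at C3 and C5 to give aromatic ring A. The closest known chemistry is the terminal acylation of beta-triketone trianions by esters followed by biomimetic aldol aromatization of the tetracarbonyl chains to resorcinols; the oxalate is a new partner whose electrophilic carbonyl brings its own ester into the ring. No stereocentre is set, because the two transient centres of 12 disappear on aromatization. The step needs C2-to-C1 closure over C6 attack on the aryl ketone, over oxygen closure to a pyranone or butenolide, and over five-ring Dieckmann closure onto the ester. This is secured because the keto carbonyl next to the ester is the most electrophilic position, the aryl ketone is screened by its two ortho methoxymethoxy groups, and the weakly basic work-up avoids both the acid that favours pyranones and the hot alkoxide that favours Dieckmann closure.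

Step 6
Reactants: 13 methyl 2-[2,6-bis(methoxymethoxy)-4-methylbenzoyl]-3,5-dihydroxybenzoate
Product: 15 methyl 5-(benzyloxy)-2-[2,6-bis(methoxymethoxy)-4-methylbenzoyl]-3-methoxybenzoate, via monobenzyl ether 14 (not isolated)
Conditions: BnBr (1.05 equiv), K2CO3, DMF, 0 °C → rt; then MeI (excess), 45 °C
Reagents that add atoms: benzyl bromide, BrCc1ccccc1; iodomethane, CI
Why: in this one-pot sequential Williamson etherification the C5 hydroxyl, para to the ketone and free of hydrogen bonding, is the more acidic and should take the single equivalent of benzyl bromide, whereas the C3 hydroxyl chelated to the ketone is alkylated only by the excess iodomethane on warming.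

Step 7
Reactants: 15 methyl 5-(benzyloxy)-2-[2,6-bis(methoxymethoxy)-4-methylbenzoyl]-3-methoxybenzoate
Product: 16 methyl 5-(benzyloxy)-2-(2,6-dihydroxy-4-methylbenzoyl)-3-methoxybenzoate
Conditions: HCl (cat.), MeOH, 45 °C
Reagents that add atoms: none
Why: acid-catalysed acetal exchange with methanol should remove both methoxymethyl groups as dimethoxymethane, while the benzyl ether, the methyl ether and the methyl ester (in methanol) stay intact.

Step 8
Reactants: 16 methyl 5-(benzyloxy)-2-(2,6-dihydroxy-4-methylbenzoyl)-3-methoxybenzoate
Product: 17 methyl 2-[2-(acetyloxy)-6-hydroxy-4-methylbenzoyl]-5-(benzyloxy)-3-methoxybenzoate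
Conditions: Ac2O (1.05 equiv), pyridine, CH2Cl2, 0 °C
Reagents that add atoms: acetic anhydride, CC(=O)OC(C)=O
Why: O-acylation of one of the two equivalent ring B phenols should be self-limiting, because the ketone can chelate only one ortho hydroxyl at a time and, once the free one is acetylated, the remaining hydroxyl is held in the hydrogen bond and is much less nucleophilic.

Step 9
Reactants: 17 methyl 2-[2-(acetyloxy)-6-hydroxy-4-methylbenzoyl]-5-(benzyloxy)-3-methoxybenzoate
Product: 18 penibenzophenone C, methyl 2-[2-(acetyloxy)-6-hydroxy-4-methylbenzoyl]-5-hydroxy-3-methoxybenzoate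
Conditions: H2 (1 atm), Pd/C, EtOAc, rt
Reagents that add atoms: none
Why: catalytic hydrogenolysis of the benzyl aryl ether under neutral conditions should free the C5 hydroxyl without touching the aryl acetate, the methyl ester or the hindered diaryl ketone.

Compound list
1 | orcinol (5-methylbenzene-1,3-diol) | Cc1cc(O)cc(O)c1 | starting material
2 | 1,3-bis(methoxymethoxy)-5-methylbenzene | COCOc1cc(C)cc(OCOC)c1 | intermediate
3 | 2-lithio-1,3-bis(methoxymethoxy)-5-methylbenzene (aryllithium, not isolated) | [Li]c1c(OCOC)cc(C)cc1OCOC | intermediate
4 | 2,6-bis(methoxymethoxy)-4-methylbenzaldehyde | O=Cc1c(OCOC)cc(C)cc1OCOC | intermediate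
5 | acetylacetone (pentane-2,4-dione) | CC(=O)CC(C)=O | starting material
6 | dilithium dienolate (1,3-dianion) of acetylacetone (not isolated) | [Li+].[Li+].C=C([O-])C=C(C)[O-] | intermediate
7 | 6-[2,6-bis(methoxymethoxy)-4-methylphenyl]-6-hydroxyhexane-2,4-dione (racemic) | CC(=O)CC(=O)CC(O)c1c(OCOC)cc(C)cc1OCOC | intermediate
8 | 1-[2,6-bis(methoxymethoxy)-4-methylphenyl]hexane-1,3,5-trione | CC(=O)CC(=O)CC(=O)c1c(OCOC)cc(C)cc1OCOC | intermediate
9 | dimethyl oxalate | COC(=O)C(=O)OC | starting material
10 | trilithium trienolate (trianion) of 8 (not isolated) | [Li+].[Li+].[Li+].C=C([O-])C=C([O-])C=C([O-])c1c(OCOC)cc(C)cc1OCOC | intermediate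
11 | methyl 8-[2,6-bis(methoxymethoxy)-4-methylphenyl]-2,4,6,8-tetraoxooctanoate (formed as its lithium polyenolate, drawn neutral, not isolated) | COC(=O)C(=O)CC(=O)CC(=O)CC(=O)c1c(OCOC)cc(C)cc1OCOC | intermediate
12 | methyl 2-[2,6-bis(methoxymethoxy)-4-methylbenzoyl]-1-hydroxy-3,5-dioxocyclohexane-1-carboxylate (transient mixture of diastereomers, not isolated) | COC(=O)C1(O)CC(=O)CC(=O)C1C(=O)c1c(OCOC)cc(C)cc1OCOC | intermediate
13 | methyl 2-[2,6-bis(methoxymethoxy)-4-methylbenzoyl]-3,5-dihydroxybenzoate | COC(=O)c1cc(O)cc(O)c1C(=O)c1c(OCOC)cc(C)cc1OCOC | intermediate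
14 | methyl 5-(benzyloxy)-2-[2,6-bis(methoxymethoxy)-4-methylbenzoyl]-3-hydroxybenzoate (not isolated) | COC(=O)c1cc(OCc2ccccc2)cc(O)c1C(=O)c1c(OCOC)cc(C)cc1OCOC | intermediate
15 | methyl 5-(benzyloxy)-2-[2,6-bis(methoxymethoxy)-4-methylbenzoyl]-3-methoxybenzoate | COC(=O)c1cc(OCc2ccccc2)cc(OC)c1C(=O)c1c(OCOC)cc(C)cc1OCOC | intermediate
16 | methyl 5-(benzyloxy)-2-(2,6-dihydroxy-4-methylbenzoyl)-3-methoxybenzoate | COC(=O)c1cc(OCc2ccccc2)cc(OC)c1C(=O)c1c(O)cc(C)cc1O | intermediate
17 | methyl 2-[2-(acetyloxy)-6-hydroxy-4-methylbenzoyl]-5-(benzyloxy)-3-methoxybenzoate | COC(=O)c1cc(OCc2ccccc2)cc(OC)c1C(=O)c1c(O)cc(C)cc1OC(C)=O | intermediate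
18 | penibenzophenone C, methyl 2-[2-(acetyloxy)-6-hydroxy-4-methylbenzoyl]-5-hydroxy-3-methoxybenzoate (no stereocentres) | COC(=O)c1cc(O)cc(OC)c1C(=O)c1c(O)cc(C)cc1OC(C)=O | target

Total step count: 9
Longest linear sequence: 9 steps, from orcinol 1 (5 and 9 are bought).

Steps most likely to fail

1. Step 5. The acylated chain may close through oxygen to a pyranone or butenolide, or by five-ring Dieckmann attack on the remaining ester, instead of the six-ring aldol, and the oxalate may be attacked twice. Fallback by known chemistry, setting out from aldehyde 4 and coming back at 13: lithium methyl propiolate (methyl propiolate, LiN(iPr)2, THF, −78 °C) is added to 4 to give racemic methyl 4-[2,6-bis(methoxymethoxy)-4-methylphenyl]-4-hydroxybut-2-ynoate F1. MnO2 in CH2Cl2 then oxidizes this to the ynone methyl 4-[2,6-bis(methoxymethoxy)-4-methylphenyl]-4-oxobut-2-ynoate F2. A Diels–Alder reaction of F2 with 1-methoxy-1,3-bis(trimethylsilyloxy)buta-1,3-diene in toluene should give the cycloadduct methyl 2-[2,6-bis(methoxymethoxy)-4-methylbenzoyl]-3-methoxy-3,5-bis(trimethylsilyloxy)cyclohexa-1,4-diene-1-carboxylate F3 (racemic, not isolated). F3 loses methanol and, on work-up with dilute aqueous citric acid, its silyl groups to give 13. The unsubstituted diene terminus should add to the alkyne carbon beta to the ketone, the stronger acceptor, which places the ketene acetal carbon, the later C3 oxygen, next to the aroyl group.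

2. Step 4. The oxidant may attack the doubly activated methylene groups as well, or the sensitive triketone may cyclodehydrate during oxidation and isolation. Fallback setting out from 2 (through aryllithium 3) and coming back at 8: 3 is quenched with methyl chloroformate to give methyl 2,6-bis(methoxymethoxy)-4-methylbenzoate F4. Dianion 6 (two to three equivalents, THF, 0 °C → rt) is then aroylated by F4 at its terminal carbon in a Claisen condensation. This delivers 8 directly at the ketone oxidation level, so that no oxidation step is needed.

3. Step 8. Acetylation may run on to both ring B hydroxyls and so lose mono-selectivity. Fallback setting out from 16 and coming back at 17: exhaustive acetylation (Ac2O in excess, DMAP, pyridine) should give the diacetate methyl 5-(benzyloxy)-2-[2,6-bis(acetyloxy)-4-methylbenzoyl]-3-methoxybenzoate F5. One equivalent of pyrrolidine in CH2Cl2 at 0 °C then removes a single aryl acetate by aminolysis. The phenol set free chelates the ketone and should slow cleavage of the second acetate, so that the desymmetrization is done by subtraction.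

Further compounds
F1 | step 5 | methyl 4-[2,6-bis(methoxymethoxy)-4-methylphenyl]-4-hydroxybut-2-ynoate (racemic) | COC(=O)C#CC(O)c1c(OCOC)cc(C)cc1OCOC
F2 | step 5 | methyl 4-[2,6-bis(methoxymethoxy)-4-methylphenyl]-4-oxobut-2-ynoate | COC(=O)C#CC(=O)c1c(OCOC)cc(C)cc1OCOC
F3 | step 5 | methyl 2-[2,6-bis(methoxymethoxy)-4-methylbenzoyl]-3-methoxy-3,5-bis(trimethylsilyloxy)cyclohexa-1,4-diene-1-carboxylate (racemic, not isolated) | COC(=O)C1=C(C(=O)c2c(OCOC)cc(C)cc2OCOC)C(OC)(O[Si](C)(C)C)C=C(O[Si](C)(C)C)C1
F4 | step 4 | methyl 2,6-bis(methoxymethoxy)-4-methylbenzoate | COC(=O)c1c(OCOC)cc(C)cc1OCOC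
F5 | step 8 | methyl 5-(benzyloxy)-2-[2,6-bis(acetyloxy)-4-methylbenzoyl]-3-methoxybenzoate | COC(=O)c1cc(OCc2ccccc2)cc(OC)c1C(=O)c1c(OC(C)=O)cc(C)cc1OC(C)=O
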